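**Retrosynthetic overview** (side chain numbered C1'–C16' from the benzylic carbon; target is 2'E,5'R,6'E,11'R)
1. C12' ketone, made last: Weinreb amide plus sulfone-stabilised prenyl anion, then SmI2 desulfonylation.
2. C5'–C6': asymmetric CrCl2/NiCl2 coupling of an (E)-vinyl iodide (C6'–C12') with a β,γ-unsaturated aldehyde (arene plus C1'–C5'); this sets C5'.
3. C6'–C12' with both methyl groups and C11': the ring carbons of 2,6-dimethylphenol. Hydrogenate to meso cis-2,6-dimethylcyclohexanone, break its mirror symmetry by enantioselective deprotonation (key step), cleave the enol C=C with ozone, turn the methyl ketone into the alkyne for methylalumination/iodination.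
4. Arene plus C1'–C5': Cp2ZrCl2-catalysed methylalumination of but-3-yn-1-ol, then NiCl2(PPh3)2-catalysed coupling with the chloromethyl arene from 4-methoxy-2-methylphenol.
5. Rings: no ring of the target is built (the arene is bought); the only ring made, the cyclohexane of step 1, is opened again in step 4.

Assumption: the antipodes chosen for the two chiral reagents (magnesium bisamide in step 3, chromium ligand in step 12) are those expected by analogy with close precedents to give the drawn products; if either gives the opposite sense, its equally available mirror-image form is used.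

**Step 1**
Reactants: 1 2,6-dimethylphenol
Product: 2 cis-2,6-dimethylcyclohexan-1-ol (2R,6S; meso)
Conditions: H2 (5 bar), Rh/Al2O3 (5 wt %), hexane, 25 °C
Reagents that add atoms: none
Why: Heterogeneous arene hydrogenation delivers all hydrogens from the catalyst surface to one ring face, so the two methyl groups end cis (meso) whatever the carbinol configuration.

**Step 2**
Reactants: 2 cis-2,6-dimethylcyclohexan-1-ol
Product: 3 cis-2,6-dimethylcyclohexan-1-one (2R,6S; meso)
Conditions: NaOCl (1.1 equiv), TEMPO (1 mol %), KBr (0.1 equiv), CH2Cl2/aq. NaHCO3, 0 °C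
Reagents that add atoms: none
Why: TEMPO/hypochlorite (Anelli) oxidation of a secondary alcohol is complete in minutes at pH 9 and 0 °C, so the cis α,α'-dimethyl ketone forms without epimerisation.

**Step 3**
Reactants: 3 cis-2,6-dimethylcyclohexan-1-one
Product: 5 {[(6R)-2,6-dimethylcyclohex-1-en-1-yl]oxy}(trimethyl)silane, via amidomagnesium enolate 4 (not isolated)
Conditions: Bu2Mg (1 equiv), (R,R)-bis(1-phenylethyl)amine (2 equiv), THF, reflux; then TMSCl (4 equiv), DMPU (0.5 equiv), 3, THF, −78 °C
Reagents that add atoms: chlorotrimethylsilane, C[Si](C)(C)Cl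
Why: Enantioselective deprotonation of a meso ketone by the C2-symmetric chiral amide base Mg[N(CHMePh)2]2 (Simpkins–Koga-type desymmetrisation, in situ silyl trapping) removes one of the two enantiotopic axial α-hydrogens, leaving the untouched α-carbon as the (R) centre that becomes C11'.

**Step 4**
Reactants: 5 {[(6R)-2,6-dimethylcyclohex-1-en-1-yl]oxy}(trimethyl)silane
Product: 8 (2R)-2-methyl-6-oxoheptanoic acid, via methoxy hydroperoxide silyl ester 6 (not isolated), via trimethylsilyl keto ester 7 (not isolated)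
Conditions: O3, CH2Cl2/MeOH (4:1), −78 °C; Me2S, −78 → 20 °C; aqueous work-up
Reagents that add atoms: ozone, O=[O+][O-]
Why: Ozonolysis of a silyl enol ether cleaves the enol C=C into a methyl ketone and a silyl ester (methanol traps the carbonyl oxide, Me2S reduces the hydroperoxide), and the stereocentre is not involved.

**Step 5**
Reactants: 8 (2R)-2-methyl-6-oxoheptanoic acid
Product: 11 (2R)-2-methylhept-6-ynoic acid, via dilithium enolate carboxylate 9 (not isolated), via enol phosphate 10 (not isolated)
Conditions: LDA (2.1 equiv), THF, −78 °C; ClP(O)(OEt)2 (1.05 equiv), −78 → 0 °C; LDA (2.3 equiv), −78 → −20 °C; aq. HCl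
Reagents that add atoms: none
Why: Negishi one-pot conversion of a methyl ketone into a terminal alkyne (kinetic enolate, enol phosphate, E2 elimination), in which the lithium carboxylate resists α-deprotonation below 0 °C so the (R) centre is kept.

**Step 6**
Reactants: 11 (2R)-2-methylhept-6-ynoic acid
Product: 13 (2R)-N-methoxy-N,2-dimethylhept-6-ynamide, via acyl imidazolide 12 (not isolated)
Conditions: CDI (1.1 equiv), CH2Cl2, 20 °C; then MeNH(OMe)·HCl (1.3 equiv), 20 °C
Reagents that add atoms: N,O-dimethylhydroxylamine hydrochloride, CNOC.Cl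
Why: Weinreb amide formation through the acyl imidazolide uses no base strong enough to enolise the α-centre.

**Step 7**
Reactants: 13 (2R)-N-methoxy-N,2-dimethylhept-6-ynamide
Product: 15 (2R,6E)-7-iodo-N-methoxy-N,2,6-trimethylhept-6-enamide, via alkenyl(dimethyl)alane 14 (not isolated)
Conditions: Me3Al (3 equiv), Cp2ZrCl2 (0.5 equiv), CH2Cl2, 0 → 20 °C; then I2 (1.3 equiv), THF, −30 → 0 °C
Reagents that add atoms: trimethylaluminium, C[Al](C)C; iodine, II
Why: Negishi Cp2ZrCl2-catalysed carboalumination adds methyl and aluminium syn across the terminal alkyne (methyl to the inner carbon), and iodinolysis of the C–Al bond with retention gives the (E)-vinyl iodide.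

**Step 8**
Reactants: 16 4-methoxy-2-methylphenol
Product: 17 2-(hydroxymethyl)-4-methoxy-6-methylphenol
Conditions: 37 % aq. CH2O (3 equiv), NaOH (1.0 equiv), H2O, 20 °C; AcOH to pH 6
Reagents that add atoms: formaldehyde, C=O
Why: Base-mediated ortho-hydroxymethylation of a phenolate (Lederer–Manasse reaction) can only occur at the single free ortho position because the para position carries the methoxy group.

**Step 9**
Reactants: 17 2-(hydroxymethyl)-4-methoxy-6-methylphenol
Product: 20 2-(chloromethyl)-4-methoxy-6-methylphenyl acetate, via benzylic acetate 18 (not isolated), via chloromethyl phenol 19 (not isolated)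
Conditions: AcCl (6 equiv, neat), 20 → 40 °C
Reagents that add atoms: acetyl chloride, CC(=O)Cl
Why: Acetyl chloride acetylates the benzylic alcohol, the liberated HCl exchanges the activated ortho-hydroxybenzylic acetate for chloride, and the phenol is then acetylated, giving a protected benzylic electrophile.

**Step 10**
Reactants: 21 but-3-yn-1-ol; 20 2-(chloromethyl)-4-methoxy-6-methylphenyl acetate
Product: 23 2-[(2E)-5-hydroxy-3-methylpent-2-en-1-yl]-4-methoxy-6-methylphenyl acetate, via alkenylalane alkoxide 22 (not isolated)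
Conditions: 21 (1.3 equiv), Me3Al (3 equiv), Cp2ZrCl2 (0.25 equiv), CH2Cl2, 20 °C; evaporate, THF; 20, NiCl2(PPh3)2 (3 mol %) pre-reduced with n-BuLi (6 mol %) to zerovalent nickel, 20 °C; cold dilute HCl
Reagents that add atoms: trimethylaluminium, C[Al](C)C
Why: Negishi methylalumination of the alkynol (syn addition, E geometry) followed by cross-coupling of the alkenylalane with the benzylic chloride on a zerovalent nickel catalyst (Negishi/Lipshutz type) forms the C1'–C2' bond with retention of the E geometry.

**Step 11**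
Reactants: 23 2-[(2E)-5-hydroxy-3-methylpent-2-en-1-yl]-4-methoxy-6-methylphenyl acetate
Product: 24 4-methoxy-2-methyl-6-[(2E)-3-methyl-5-oxopent-2-en-1-yl]phenyl acetate
Conditions: Dess–Martin periodinane (1.2 equiv), NaHCO3, CH2Cl2, 0 °C; used crude at once
Reagents that add atoms: none
Why: Dess–Martin oxidation under bicarbonate buffer gives the β,γ-unsaturated aldehyde without moving the trisubstituted double bond, and the aryl acetate shields the electron-rich phenol from the oxidant.

**Step 12**
Reactants: 15 (2R,6E)-7-iodo-N-methoxy-N,2,6-trimethylhept-6-enamide; 24 4-methoxy-2-methyl-6-[(2E)-3-methyl-5-oxopent-2-en-1-yl]phenyl acetate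
Product: 26 (2R,6E,8R,10E)-8-hydroxy-12-(2-hydroxy-5-methoxy-3-methylphenyl)-N-methoxy-N,2,6,10-tetramethyldodeca-6,10-dienamide, via aryl acetate adduct 25 (not isolated)
Conditions: CrCl2 (10 mol %), Kishi oxazoline–sulfonamide ligand (11 mol %), 1,8-bis(dimethylamino)naphthalene (11 mol %), NiCl2·(2,9-dimethyl-1,10-phenanthroline) (2 mol %), Mn (2 equiv), Cp2ZrCl2 (1.1 equiv), LiCl (2 equiv), MeCN, 20 °C; aqueous work-up; then K2CO3 (0.3 equiv), MeOH, 20 °C
Reagents that add atoms: none
Why: Catalytic asymmetric Nozaki–Hiyama–Kishi coupling in which nickel activates the C–I bond with retention of the E geometry and the chiral CrCl2–sulfonamide complex adds the alkenyl group to one aldehyde face to set C5' as (R), after which catalytic methanolysis frees the hindered phenol.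

**Step 13**
Reactants: 26 (2R,6E,8R,10E)-8-hydroxy-12-(2-hydroxy-5-methoxy-3-methylphenyl)-N-methoxy-N,2,6,10-tetramethyldodeca-6,10-dienamide; 27 prenyl phenyl sulfone
Product: 29 2-[(2E,5R,6E,11R)-5-hydroxy-3,7,11,15-tetramethyl-12-oxo-13-(phenylsulfonyl)hexadeca-2,6,14-trien-1-yl]-4-methoxy-6-methylphenol, via lithiated sulfone 28 (not isolated)
Conditions: 27 (4.5 equiv), n-BuLi (4.3 equiv), THF, −78 °C; add 26, −78 → −20 °C; H2O
Reagents that add atoms: none
Why: Acylation of a sulfone-stabilised allyl anion by a Weinreb amide occurs at the anion's α-carbon (avoiding the γ-attack of prenyl metals) and stops at the chelated tetrahedral intermediate, the excess anion only deprotonating the phenol and the alcohol.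

**Step 14**
Reactants: 29 2-[(2E,5R,6E,11R)-5-hydroxy-3,7,11,15-tetramethyl-12-oxo-13-(phenylsulfonyl)hexadeca-2,6,14-trien-1-yl]-4-methoxy-6-methylphenol
Product: 30 2-[(2E,5R,6E,11R)-5-hydroxy-3,7,11,15-tetramethyl-12-oxohexadeca-2,6,14-trien-1-yl]-4-methoxy-6-methylphenol
Conditions: SmI2 (3 equiv), THF/MeOH (10:1), −78 °C; pH 7 buffer
Reagents that add atoms: none
Why: SmI2 reductive desulfonylation of a β-keto sulfone gives a dienolate that is protonated at the α-carbon under kinetic control, leaving the β,γ-unsaturated ketone and the adjacent C11' centre untouched.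

**Compound list**
1 | 2,6-dimethylphenol | Cc1cccc(C)c1O | starting material
2 | cis-2,6-dimethylcyclohexan-1-ol (2R,6S; meso; mainly the all-cis 1-epimer) | C[C@H]1CCC[C@@H](C)C1O | intermediate
3 | cis-2,6-dimethylcyclohexan-1-one (2R,6S; meso) | C[C@H]1CCC[C@@H](C)C1=O | intermediate
4 | [(R,R)-bis(1-phenylethyl)amido]magnesium (6R)-2,6-dimethylcyclohex-1-en-1-olate | C[C@@H]1CCCC(C)=C1[O-].[Mg+2].C[C@@H]([N-][C@H](C)c1ccccc1)c1ccccc1 | intermediate
5 | {[(6R)-2,6-dimethylcyclohex-1-en-1-yl]oxy}(trimethyl)silane | C[C@@H]1CCCC(C)=C1O[Si](C)(C)C | intermediate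
6 | trimethylsilyl (2R)-6-hydroperoxy-6-methoxy-2-methylheptanoate (C6 epimers) | COC(C)(OO)CCC[C@@H](C)C(=O)O[Si](C)(C)C | intermediate
7 | trimethylsilyl (2R)-2-methyl-6-oxoheptanoate | CC(=O)CCC[C@@H](C)C(=O)O[Si](C)(C)C | intermediate
8 | (2R)-2-methyl-6-oxoheptanoic acid | CC(=O)CCC[C@@H](C)C(=O)O | intermediate
9 | dilithium (2R)-2-methyl-6-oxidohept-6-enoate | [Li+].[Li+].[O-]C(=C)CCC[C@@H](C)C(=O)[O-] | intermediate
10 | lithium (2R)-6-[(diethoxyphosphoryl)oxy]-2-methylhept-6-enoate | [Li+].CCOP(=O)(OCC)OC(=C)CCC[C@@H](C)C(=O)[O-] | intermediate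
11 | (2R)-2-methylhept-6-ynoic acid | C#CCCC[C@@H](C)C(=O)O | intermediate
12 | (2R)-1-(1H-imidazol-1-yl)-2-methylhept-6-yn-1-one | C#CCCC[C@@H](C)C(=O)n1ccnc1 | intermediate
13 | (2R)-N-methoxy-N,2-dimethylhept-6-ynamide | C#CCCC[C@@H](C)C(=O)N(C)OC | intermediate
14 | (2R,6E)-7-(dimethylalumanyl)-N-methoxy-N,2,6-trimethylhept-6-enamide | CON(C)C(=O)[C@H](C)CCC/C(C)=C/[Al](C)C | intermediate
15 | (2R,6E)-7-iodo-N-methoxy-N,2,6-trimethylhept-6-enamide | CON(C)C(=O)[C@H](C)CCC/C(C)=C/I | intermediate
16 | 4-methoxy-2-methylphenol | COc1ccc(O)c(C)c1 | starting material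
17 | 2-(hydroxymethyl)-4-methoxy-6-methylphenol | COc1cc(C)c(O)c(CO)c1 | intermediate
18 | (2-hydroxy-5-methoxy-3-methylphenyl)methyl acetate | COc1cc(C)c(O)c(COC(C)=O)c1 | intermediate
19 | 2-(chloromethyl)-4-methoxy-6-methylphenol | COc1cc(C)c(O)c(CCl)c1 | intermediate
20 | 2-(chloromethyl)-4-methoxy-6-methylphenyl acetate | COc1cc(C)c(OC(C)=O)c(CCl)c1 | intermediate
21 | but-3-yn-1-ol | C#CCCO | starting material
22 | dimethylaluminium (3E)-4-(dimethylalumanyl)-3-methylbut-3-en-1-olate | C[Al](C)/C=C(\C)CCO[Al](C)C | intermediate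
23 | 2-[(2E)-5-hydroxy-3-methylpent-2-en-1-yl]-4-methoxy-6-methylphenyl acetate | CC(=O)Oc1c(C)cc(OC)cc1C/C=C(\C)CCO | intermediate
24 | 4-methoxy-2-methyl-6-[(2E)-3-methyl-5-oxopent-2-en-1-yl]phenyl acetate | CC(=O)Oc1c(C)cc(OC)cc1C/C=C(\C)CC=O | intermediate
25 | (2R,6E,8R,10E)-12-(2-acetoxy-5-methoxy-3-methylphenyl)-8-hydroxy-N-methoxy-N,2,6,10-tetramethyldodeca-6,10-dienamide | CC(=O)Oc1c(C)cc(OC)cc1C/C=C(\C)C[C@@H](O)/C=C(\C)CCC[C@@H](C)C(=O)N(C)OC | intermediate
26 | (2R,6E,8R,10E)-8-hydroxy-12-(2-hydroxy-5-methoxy-3-methylphenyl)-N-methoxy-N,2,6,10-tetramethyldodeca-6,10-dienamide | COc1cc(C)c(O)c(C/C=C(\C)C[C@@H](O)/C=C(\C)CCC[C@@H](C)C(=O)N(C)OC)c1 | intermediate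
27 | [(3-methylbut-2-en-1-yl)sulfonyl]benzene (prenyl phenyl sulfone) | CC(C)=CCS(=O)(=O)c1ccccc1 | starting material
28 | lithium 3-methyl-1-(phenylsulfonyl)but-2-en-1-ide | [Li+].CC(C)=C[CH-]S(=O)(=O)c1ccccc1 | intermediate
29 | 2-[(2E,5R,6E,11R)-5-hydroxy-3,7,11,15-tetramethyl-12-oxo-13-(phenylsulfonyl)hexadeca-2,6,14-trien-1-yl]-4-methoxy-6-methylphenol (C13 epimers) | COc1cc(C)c(O)c(C/C=C(\C)C[C@@H](O)/C=C(\C)CCC[C@@H](C)C(=O)C(C=C(C)C)S(=O)(=O)c2ccccc2)c1 | intermediate
30 | 2-[(2E,5R,6E,11R)-5-hydroxy-3,7,11,15-tetramethyl-12-oxohexadeca-2,6,14-trien-1-yl]-4-methoxy-6-methylphenol | COc1cc(C)c(O)c(C/C=C(\C)C[C@@H](O)/C=C(\C)CCC[C@@H](C)C(=O)CC=C(C)C)c1 | target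

**Step count and risks**
Total step count: 14. Longest linear sequence: 10 steps (steps 1–7, then 12, 13, 14); the arene branch (steps 8–11) joins at step 12.

The three steps most likely to fail:

Step 3. The enantiomer ratio (and the sense) of the deprotonation rests on reagent control alone, and any trans-ketone left from steps 1–2 erodes it further. The fallback abandons asymmetric deprotonation for classical resolution and sets out from 3. TMSOTf/Et3N in CH2Cl2 at 0 °C gives the racemic silyl enol ether F1. Cleavage with RuCl3 (cat.)/NaIO4 in MeCN/H2O gives racemic 2-methyl-6-oxoheptanoic acid F2. Crystallisation with 1-phenylethylamine (whichever enantiomer gives the less soluble salt of the (R)-acid) gives the 1-phenylethylammonium salt F3. Acidification with dilute HCl comes back to the route at 8.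

Step 5. The excess amide base may partly deprotonate the carboxylate α-carbon (racemising C11'), or the chlorophosphate may attack the carboxylate. The fallback removes the acidifying group before the base steps and sets out from 8. BH3·THF at −20 °C reduces the carboxyl group faster than the ketone and gives the keto alcohol F4. LDA (2.1 equiv) gives the dilithium alkoxide enolate F5, ClP(O)(OEt)2 gives the enol phosphate F6, and further LDA gives the alkynol F7. Oxidation with TEMPO (cat.)/NaOCl (cat.)/NaClO2 comes back to the route at 11.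

Step 12. Facial selectivity at C5' depends entirely on the chiral chromium ligand, and the C5' epimer would be hard to separate because the two centres are remote. The fallback sets C5' by reduction instead and sets out from 15 and 24. The same coupling run with 2,2'-bipyridine in place of the chiral ligand gives the epimeric alcohol mixture F8. MnO2 in CH2Cl2 gives the dienone F9. Reduction with (S)-2-methyl-CBS-oxazaborolidine (cat.) and catecholborane in toluene at −78 °C (alkenyl as the large group, giving 8R) comes back to the route at 25, which is now isolated and deacetylated to 26 as in step 12.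

**Further compounds**
F1 | step 3 | trimethyl[(2,6-dimethylcyclohex-1-en-1-yl)oxy]silane (racemic) | CC1CCCC(C)=C1O[Si](C)(C)C
F2 | step 3 | 2-methyl-6-oxoheptanoic acid (racemic) | CC(=O)CCCC(C)C(=O)O
F3 | step 3 | 1-phenylethan-1-aminium (2R)-2-methyl-6-oxoheptanoate (configuration of the amine not encoded in the SMILES) | CC(=O)CCC[C@@H](C)C(=O)[O-].CC([NH3+])c1ccccc1
F4 | step 5 | (6R)-7-hydroxy-6-methylheptan-2-one | CC(=O)CCC[C@@H](C)CO
F5 | step 5 | dilithium (6R)-6-methylhept-1-ene-2,7-diolate | [Li+].[Li+].[O-]C(=C)CCC[C@@H](C)C[O-]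
F6 | step 5 | lithium (2R)-6-[(diethoxyphosphoryl)oxy]-2-methylhept-6-en-1-olate | [Li+].CCOP(=O)(OCC)OC(=C)CCC[C@@H](C)C[O-]
F7 | step 5 | (2R)-2-methylhept-6-yn-1-ol | C#CCCC[C@@H](C)CO
F8 | step 12 | (2R,6E,8RS,10E)-12-(2-acetoxy-5-methoxy-3-methylphenyl)-8-hydroxy-N-methoxy-N,2,6,10-tetramethyldodeca-6,10-dienamide | CC(=O)Oc1c(C)cc(OC)cc1C/C=C(\C)CC(O)/C=C(\C)CCC[C@@H](C)C(=O)N(C)OC
F9 | step 12 | (2R,6E,10E)-12-(2-acetoxy-5-methoxy-3-methylphenyl)-N-methoxy-N,2,6,10-tetramethyl-8-oxododeca-6,10-dienamide | CC(=O)Oc1c(C)cc(OC)cc1C/C=C(\C)CC(=O)/C=C(\C)CCC[C@@H](C)C(=O)N(C)OC
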